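**Plan**

Numbering (decalin): C1 ketone, C2 CO2Me, C3 hexadecyl, C4, C4a, C5 CO2Me, C6 hexadecyl, C7, C8 CO2Me, C8a. Ring B is opened at C2=C3 (intramolecular Knoevenagel) and C1–C2 (acylation of a malonate half-ester); the C3 acyl chain is taken off C4 (C3–C4, acylation of an alkylzinc) and the ester carbon off C8 (carbonylation of an enol triflate).
Ring A is then a cyclohexenone, cut at C4a–C5, C4a–C8a and C6=C7 into silyl-protected glycolaldehyde, methyl 3-oxononadecanoate and tert-butyl acetoacetate.
Enabling feature: C4a is a ring methine whose ring neighbours C5 and C8a each carry a carboxyl carbon, and the C6=C7 alkene lies β,γ to C8. With C8 written as a ketone, ring A (C4a–C5–C6–C7–C8–C8a) is the cyclohexenone that one aldehyde and two different β-keto esters give by Knoevenagel, Michael and aldol steps.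
Forward order: ring A first, then the C8 carboxyl, reduction of C8=C8a, the C3 ketone chain on C4, and ring B last.
Stereochemistry: C4a from the catalyst-controlled Michael addition; C5 by equilibration trans to the C4a substituent; C8 and C8a together by cis hydrogenation on the face away from that substituent, which also gives the cis ring fusion.

Key step: step 2

Assumption: the quinine-derived squaramide is taken to give the (R) centre at C4a of the Michael adduct, and (R)-BINAP to be the ligand matched with the substrate bias in the hydrogenation; if either sense proves opposite, the quinidine-derived catalyst or (S)-BINAP is used and nothing else changes.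

**Route**

Step 1
Reactants: 1 heptadecanoyl chloride; 2 Meldrum's acid
Product: 4 methyl 3-oxononadecanoate, via heptadecanoyl Meldrum's acid 3 (not isolated)
Conditions: pyridine, CH2Cl2, 0 °C to rt; then MeOH, reflux
Reagents that add atoms: methanol, CO
Why: C-acylation of Meldrum's acid by the acid chloride and thermal methanolysis with loss of acetone and CO2 (Oikawa–Yonemitsu β-keto ester synthesis) is the standard two-carbon homologation of a fatty acyl chloride.

Step 2
Reactants: 4 methyl 3-oxononadecanoate; 5 (tert-butyldimethylsilyloxy)acetaldehyde; 6 tert-butyl acetoacetate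
Product: 10 1-tert-butyl 3-methyl (1R,2S,3S)-2-[(tert-butyldimethylsilyloxy)methyl]-4-hexadecyl-6-oxocyclohex-4-ene-1,3-dicarboxylate, via alkylidene keto ester 7 (not isolated), via Michael adduct 8 (not isolated), via cyclic ketol 9 (not isolated)
Conditions: (i) 4 + 5, piperidine/AcOH (5 mol %), 4 Å MS, CH2Cl2, 0 °C; silica plug, switch to toluene; (ii) 6, quinine-derived 3,5-bis(trifluoromethyl)phenyl squaramide (5 mol %), toluene, −20 °C; (iii) pyrrolidine/AcOH (20 mol %), 40 °C
Reagents that add atoms: none
Why: Amine-catalysed Knoevenagel condensation of 5 with the long-chain keto ester 4 gives the doubly activated alkene 7 (C4a=C5); the squaramide holds its 1,3-dicarbonyl unit by hydrogen bonds while the quinuclidine delivers the enolate of 6 through C8a to one face of C4a (C8a–C4a); the acetyl methyl then closes ring A on the hexadecyl ketone by a 6-(enolexo)-exo-trig aldol addition and E1cB loss of water (C6=C7). The closest known reaction type is the cyclisation of Knoevenagel bis-adducts to Hagemann-type cyclohexenones, combined with bifunctional-amine-catalysed Michael additions of 1,3-dicarbonyl donors to alkylidene β-keto esters. C4a, the only centre that cannot epimerise, should be set by the catalyst; C5 equilibrates through its dienolate to the trans relationship with the C4a substituent; C8a is labile as a β-keto ester carbon and is fixed in step 5. Correct pairing of the two keto esters should follow from condensing 4 with the aldehyde before 6 is added and from keeping the Michael stage cold, so that retro-Michael crossover stays slow. Closure by the methyl group (C7) rather than by the chain methylene should be favoured by the easier enolisation and enamine formation of a methyl ketone and by the less crowded ketol, and dehydration into conjugation with the C8 ketone places the alkene at C6=C7.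

Step 3
Reactants: 10 ring A enone
Product: 11 3-tert-butyl 1-methyl (1S,2S)-2-[(tert-butyldimethylsilyloxy)methyl]-6-hexadecyl-4-(trifluoromethylsulfonyloxy)cyclohexa-3,5-diene-1,3-dicarboxylate
Conditions: NaH (1.05 equiv), THF, 0 °C; PhNTf2, 0 °C to rt
Reagents that add atoms: N-phenylbis(trifluoromethanesulfonimide), O=S(=O)(N(c1ccccc1)S(=O)(=O)C(F)(F)F)C(F)(F)F
Why: The most acidic proton is at C8a, so one equivalent of base should give the β-keto ester enolate, which is O-sulfonylated at the C8 oxygen (enol triflate formation) without touching C4a or C5.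

Step 4
Reactants: 11 dienyl triflate
Product: 12 (3S,4S)-2-(tert-butoxycarbonyl)-3-[(tert-butyldimethylsilyloxy)methyl]-5-hexadecyl-4-(methoxycarbonyl)cyclohexa-1,5-diene-1-carboxylic acid
Conditions: Pd(OAc)2, dppf, KOAc, CO (1 atm), DMF/H2O, 50 °C
Reagents that add atoms: carbon monoxide, [C-]#[O+]; water, O
Why: Oxidative addition of Pd(0) into the vinyl C–OTf bond, CO insertion and capture of the acyl-palladium by acetate and water (palladium-catalysed hydroxycarbonylation of an enol triflate) should install the C8 carboxyl as the free acid that directs the next step.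

Step 5
Reactants: 12 dienoic acid
Product: 13 (1R,4S,5R,6S)-6-(tert-butoxycarbonyl)-5-[(tert-butyldimethylsilyloxy)methyl]-3-hexadecyl-4-(methoxycarbonyl)cyclohex-2-ene-1-carboxylic acid
Conditions: Ru(OAc)2[(R)-BINAP] (5 mol %), H2 (80 atm), Et3N (1 equiv), MeOH, 35 °C
Reagents that add atoms: none
Why: Carboxylate-directed hydrogenation by a Ru(II)–BINAP dicarboxylate should reduce only the alkene conjugated to the bound acid (C8=C8a) and leave the unactivated C6=C7 bond; both hydrogens arrive cis on the face away from the pseudoaxial C4 substituent on C4a, which sets C8 and C8a with the substituents at C8, C8a and C4a all cis.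

Step 6
Reactants: 13 cis acid
Product: 14 2-tert-butyl 1,4-dimethyl (1R,2S,3R,4S)-3-[(tert-butyldimethylsilyloxy)methyl]-5-hexadecylcyclohex-5-ene-1,2,4-tricarboxylate
Conditions: TMSCHN2, toluene/MeOH, 0 °C
Reagents that add atoms: trimethylsilyldiazomethane, C[Si](C)(C)C=[N+]=[N-]
Why: Esterification of the acid with trimethylsilyldiazomethane in methanol is neutral and should not epimerise the all-cis triad.

Step 7
Reactants: 14 silyl ether triester
Product: 15 2-tert-butyl 1,4-dimethyl (1R,2S,3R,4S)-5-hexadecyl-3-(hydroxymethyl)cyclohex-5-ene-1,2,4-tricarboxylate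
Conditions: HF·pyridine, pyridine/THF, 0 °C; used at once
Reagents that add atoms: none
Why: Buffered fluoride cleavage of the primary silyl ether should leave the three esters and the alkene untouched.

Step 8
Reactants: 15 alcohol
Product: 16 2-tert-butyl 1,4-dimethyl (1R,2R,3R,4S)-5-hexadecyl-3-(iodomethyl)cyclohex-5-ene-1,2,4-tricarboxylate
Conditions: PPh3, I2, imidazole, CH2Cl2, 0 °C to rt
Reagents that add atoms: iodine, II
Why: Appel-type iodination converts the primary alcohol into the iodide by SN2 displacement of the alkoxyphosphonium under near-neutral conditions.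

Step 9
Reactants: 16 iodide; 1 heptadecanoyl chloride
Product: 18 2-tert-butyl 1,4-dimethyl (1R,2S,3R,4S)-5-hexadecyl-3-(2-oxooctadecyl)cyclohex-5-ene-1,2,4-tricarboxylate, via alkylzinc iodide 17 (not isolated)
Conditions: Zn dust (TMSCl/1,2-dibromoethane activation), LiCl, THF, 35 °C; then 1, Pd(PPh3)4 (5 mol %), THF, 0 °C to rt
Reagents that add atoms: none
Why: Zinc insertion into the primary C–I bond gives an ester-tolerant alkylzinc iodide, and its palladium-catalysed coupling with the acid chloride (Negishi acylation) should form the C3–C4 bond and the C3 ketone without attack on the esters.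

Step 10
Reactants: 18 keto triester
Product: 19 (1S,2R,5S,6R)-4-hexadecyl-2,5-bis(methoxycarbonyl)-6-(2-oxooctadecyl)cyclohex-3-ene-1-carboxylic acid
Conditions: TFA/CH2Cl2 (1:4), 0 °C
Reagents that add atoms: none
Why: Acidolysis of the tert-butyl ester with loss of isobutene frees only the C8a carboxyl, the future C1, while the methyl esters, the ketone and the alkene should survive brief cold TFA.

Step 11
Reactants: 19 keto acid; 20 potassium methyl malonate
Product: 22 dimethyl (1R,2S,3R,4S)-5-hexadecyl-2-(3-methoxy-3-oxopropanoyl)-3-(2-oxooctadecyl)cyclohex-5-ene-1,4-dicarboxylate, via acyl imidazolide 21 (not isolated)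
Conditions: CDI, THF, rt; then 20, MgCl2, Et3N, MeCN, rt; aq. citric acid
Reagents that add atoms: none
Why: Activation of the acid as its imidazolide, C-acylation of the magnesium enolate of the malonate half-ester and decarboxylation on acidic work-up (Masamune–Brooks β-keto ester synthesis) should form the C1–C2 bond under conditions mild enough to keep C8a intact.

Step 12
Reactants: 22 β-keto ester
Product: 24 trimethyl (4aR,5S,8R,8aS)-3,6-dihexadecyl-1-oxo-1,4,4a,5,8,8a-hexahydronaphthalene-2,5,8-tricarboxylate, via bicyclic ketol 23 (not isolated)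
Conditions: piperidine/AcOH (20 mol %), 4 Å MS, toluene, 40 °C
Reagents that add atoms: none
Why: Intramolecular Knoevenagel (aldol) condensation of the doubly activated C2 methylene with the C3 ketone closes ring B by a 6-(enolexo)-exo-trig addition, and dehydration gives the C2=C3 bond conjugated with both carbonyl groups; the buffered amine salt should not epimerise C8a, so the cis ring fusion from step 5 is kept.

**Compound list**

1 | heptadecanoyl chloride | CCCCCCCCCCCCCCCCC(=O)Cl | starting material
2 | Meldrum's acid (2,2-dimethyl-1,3-dioxane-4,6-dione) | CC1(C)OC(=O)CC(=O)O1 | starting material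
3 | heptadecanoyl Meldrum's acid, 5-(1-hydroxyheptadecylidene)-2,2-dimethyl-1,3-dioxane-4,6-dione | CCCCCCCCCCCCCCCCC(O)=C1C(=O)OC(C)(C)OC1=O | intermediate (not isolated)
4 | methyl 3-oxononadecanoate | CCCCCCCCCCCCCCCCC(=O)CC(=O)OC | intermediate
5 | (tert-butyldimethylsilyloxy)acetaldehyde | O=CCO[Si](C)(C)C(C)(C)C | starting material
6 | tert-butyl acetoacetate (tert-butyl 3-oxobutanoate) | CC(=O)CC(=O)OC(C)(C)C | starting material
7 | methyl 2-[2-(tert-butyldimethylsilyloxy)ethylidene]-3-oxononadecanoate (E/Z mixture) | CCCCCCCCCCCCCCCCC(=O)C(=CCO[Si](C)(C)C(C)(C)C)C(=O)OC | intermediate (not isolated)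
8 | 1-tert-butyl 5-methyl (3R)-2-acetyl-3-[(tert-butyldimethylsilyloxy)methyl]-4-heptadecanoylpentanedioate (epimers at C2 and C4) | CC(=O)C(C(=O)OC(C)(C)C)[C@@H](CO[Si](C)(C)C(C)(C)C)C(C(=O)OC)C(=O)CCCCCCCCCCCCCCCC | intermediate (not isolated)
9 | 1-tert-butyl 3-methyl (2S)-2-[(tert-butyldimethylsilyloxy)methyl]-4-hexadecyl-4-hydroxy-6-oxocyclohexane-1,3-dicarboxylate (other centres as mixtures) | CCCCCCCCCCCCCCCCC1(O)CC(=O)C(C(=O)OC(C)(C)C)[C@@H](CO[Si](C)(C)C(C)(C)C)C1C(=O)OC | intermediate (not isolated)
10 | 1-tert-butyl 3-methyl (1R,2S,3S)-2-[(tert-butyldimethylsilyloxy)methyl]-4-hexadecyl-6-oxocyclohex-4-ene-1,3-dicarboxylate (ring A enone; C1 of this name is the labile decalin C8a, drawn trans) | CCCCCCCCCCCCCCCCC1=CC(=O)[C@H](C(=O)OC(C)(C)C)[C@@H](CO[Si](C)(C)C(C)(C)C)[C@@H]1C(=O)OC | intermediate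
11 | 3-tert-butyl 1-methyl (1S,2S)-2-[(tert-butyldimethylsilyloxy)methyl]-6-hexadecyl-4-(trifluoromethylsulfonyloxy)cyclohexa-3,5-diene-1,3-dicarboxylate | CCCCCCCCCCCCCCCCC1=CC(OS(=O)(=O)C(F)(F)F)=C(C(=O)OC(C)(C)C)[C@@H](CO[Si](C)(C)C(C)(C)C)[C@@H]1C(=O)OC | intermediate
12 | (3S,4S)-2-(tert-butoxycarbonyl)-3-[(tert-butyldimethylsilyloxy)methyl]-5-hexadecyl-4-(methoxycarbonyl)cyclohexa-1,5-diene-1-carboxylic acid | CCCCCCCCCCCCCCCCC1=CC(C(=O)O)=C(C(=O)OC(C)(C)C)[C@@H](CO[Si](C)(C)C(C)(C)C)[C@@H]1C(=O)OC | intermediate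
13 | (1R,4S,5R,6S)-6-(tert-butoxycarbonyl)-5-[(tert-butyldimethylsilyloxy)methyl]-3-hexadecyl-4-(methoxycarbonyl)cyclohex-2-ene-1-carboxylic acid | CCCCCCCCCCCCCCCCC1=C[C@@H](C(=O)O)[C@@H](C(=O)OC(C)(C)C)[C@@H](CO[Si](C)(C)C(C)(C)C)[C@@H]1C(=O)OC | intermediate
14 | 2-tert-butyl 1,4-dimethyl (1R,2S,3R,4S)-3-[(tert-butyldimethylsilyloxy)methyl]-5-hexadecylcyclohex-5-ene-1,2,4-tricarboxylate | CCCCCCCCCCCCCCCCC1=C[C@@H](C(=O)OC)[C@@H](C(=O)OC(C)(C)C)[C@@H](CO[Si](C)(C)C(C)(C)C)[C@@H]1C(=O)OC | intermediate
15 | 2-tert-butyl 1,4-dimethyl (1R,2S,3R,4S)-5-hexadecyl-3-(hydroxymethyl)cyclohex-5-ene-1,2,4-tricarboxylate | CCCCCCCCCCCCCCCCC1=C[C@@H](C(=O)OC)[C@@H](C(=O)OC(C)(C)C)[C@@H](CO)[C@@H]1C(=O)OC | intermediate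
16 | 2-tert-butyl 1,4-dimethyl (1R,2R,3R,4S)-5-hexadecyl-3-(iodomethyl)cyclohex-5-ene-1,2,4-tricarboxylate | CCCCCCCCCCCCCCCCC1=C[C@@H](C(=O)OC)[C@@H](C(=O)OC(C)(C)C)[C@@H](CI)[C@@H]1C(=O)OC | intermediate
17 | alkylzinc iodide of 16 (iodozinciomethyl in place of iodomethyl, same configuration) | CCCCCCCCCCCCCCCCC1=C[C@@H](C(=O)OC)[C@@H](C(=O)OC(C)(C)C)[C@@H](C[Zn]I)[C@@H]1C(=O)OC | intermediate (not isolated)
18 | 2-tert-butyl 1,4-dimethyl (1R,2S,3R,4S)-5-hexadecyl-3-(2-oxooctadecyl)cyclohex-5-ene-1,2,4-tricarboxylate | CCCCCCCCCCCCCCCCC1=C[C@@H](C(=O)OC)[C@@H](C(=O)OC(C)(C)C)[C@@H](CC(=O)CCCCCCCCCCCCCCCC)[C@@H]1C(=O)OC | intermediate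
19 | (1S,2R,5S,6R)-4-hexadecyl-2,5-bis(methoxycarbonyl)-6-(2-oxooctadecyl)cyclohex-3-ene-1-carboxylic acid | CCCCCCCCCCCCCCCCC1=C[C@@H](C(=O)OC)[C@@H](C(=O)O)[C@@H](CC(=O)CCCCCCCCCCCCCCCC)[C@@H]1C(=O)OC | intermediate
20 | potassium methyl malonate (potassium 3-methoxy-3-oxopropanoate) | COC(=O)CC(=O)[O-].[K+] | starting material
21 | acyl imidazolide of 19 (1-imidazolylcarbonyl in place of the carboxyl, same configuration) | CCCCCCCCCCCCCCCCC1=C[C@@H](C(=O)OC)[C@@H](C(=O)n2ccnc2)[C@@H](CC(=O)CCCCCCCCCCCCCCCC)[C@@H]1C(=O)OC | intermediate (not isolated)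
22 | dimethyl (1R,2S,3R,4S)-5-hexadecyl-2-(3-methoxy-3-oxopropanoyl)-3-(2-oxooctadecyl)cyclohex-5-ene-1,4-dicarboxylate | CCCCCCCCCCCCCCCCC1=C[C@@H](C(=O)OC)[C@@H](C(=O)CC(=O)OC)[C@@H](CC(=O)CCCCCCCCCCCCCCCC)[C@@H]1C(=O)OC | intermediate
23 | trimethyl (4aR,5S,8R,8aS)-3,6-dihexadecyl-3-hydroxy-1-oxo-1,2,3,4,4a,5,8,8a-octahydronaphthalene-2,5,8-tricarboxylate (C2 and C3 as mixtures) | CCCCCCCCCCCCCCCCC1=C[C@@H](C(=O)OC)[C@H]2C(=O)C(C(=O)OC)C(O)(CCCCCCCCCCCCCCCC)C[C@H]2[C@@H]1C(=O)OC | intermediate (not isolated)
24 | trimethyl (4aR,5S,8R,8aS)-3,6-dihexadecyl-1-oxo-1,4,4a,5,8,8a-hexahydronaphthalene-2,5,8-tricarboxylate (CNP0149813.1) | CCCCCCCCCCCCCCCCC1=C[C@@H](C(=O)OC)[C@H]2C(=O)C(C(=O)OC)=C(CCCCCCCCCCCCCCCC)C[C@H]2[C@@H]1C(=O)OC | target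

**Step count and risks**

Total steps: 12. Longest linear sequence: 12 steps (steps 1 to 12 in one line; 5, 6, 20 and the second portion of 1 are bought).

Steps most likely to fail:

Step 2. The Michael addition is reversible and is also promoted by any achiral amine left from the Knoevenagel stage. Enantiomeric purity at C4a can therefore be eroded, and the two keto esters can exchange partners, before the aldol closure makes the adduct permanent. Fallback: setting out from 4, 5 and 6, the condensation is run with piperidinium acetate alone and no chiral catalyst. It then passes through the mirror-image Michael adduct F1 and the mirror-image ketol F2 alongside 8 and 9, and delivers 10 together with the mirror-image enone F3. Triflation of this racemate as in step 3 gives 11 with the mirror-image triflate F4, and preparative chromatography on a chiral stationary phase (SFC) returns enantiopure 11, where the route continues.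

Step 5. Insertion of the hindered tetrasubstituted alkene into the Ru–H bond may be so slow that hydrogenation of the C6=C7 bond, or delivery to the wrong face, competes. Fallback: setting out from 12, the acid is first methylated (TMSCHN2, toluene/MeOH) to the diene triester F5. Its ene-diester unit is then reduced by electron transfer (SmI2, t-BuOH, THF/DMA, −78 °C). The radical anion should be protonated at C8a on the face away from the pseudoaxial C4 substituent. After the second electron, the dienolate should be protonated at its α-carbon C8 on the face away from the new C8a ester, which keeps the C6=C7 bond in place and should give the all-cis triester under kinetic control. The route resumes at 14.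

Step 7. The liberated primary alcohol sits 1,3-cis to the C8 methyl ester and next to two further esters, so lactonisation can consume it before the iodination. Fallback: setting out from 14, the silyl ether is converted directly into the bromide F6 with triphenylphosphine dibromide (CH2Cl2, rt), so that no free alcohol is formed. Zinc insertion (Zn, LiCl, THF, 50 °C) gives the alkylzinc bromide F7, and palladium-catalysed acylation with 1 as in step 9 comes back to the route at ketone 18.

**Further compounds**

F1 | step 2 | 1-tert-butyl 5-methyl (3S)-2-acetyl-3-[(tert-butyldimethylsilyloxy)methyl]-4-heptadecanoylpentanedioate (enantiomer of 8) | CC(=O)C(C(=O)OC(C)(C)C)[C@H](CO[Si](C)(C)C(C)(C)C)C(C(=O)OC)C(=O)CCCCCCCCCCCCCCCC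
F2 | step 2 | 1-tert-butyl 3-methyl (2R)-2-[(tert-butyldimethylsilyloxy)methyl]-4-hexadecyl-4-hydroxy-6-oxocyclohexane-1,3-dicarboxylate (enantiomer of 9) | CCCCCCCCCCCCCCCCC1(O)CC(=O)C(C(=O)OC(C)(C)C)[C@H](CO[Si](C)(C)C(C)(C)C)C1C(=O)OC
F3 | step 2 | 1-tert-butyl 3-methyl (1S,2R,3R)-2-[(tert-butyldimethylsilyloxy)methyl]-4-hexadecyl-6-oxocyclohex-4-ene-1,3-dicarboxylate (enantiomer of 10) | CCCCCCCCCCCCCCCCC1=CC(=O)[C@@H](C(=O)OC(C)(C)C)[C@H](CO[Si](C)(C)C(C)(C)C)[C@H]1C(=O)OC
F4 | step 2 | 3-tert-butyl 1-methyl (1R,2R)-2-[(tert-butyldimethylsilyloxy)methyl]-6-hexadecyl-4-(trifluoromethylsulfonyloxy)cyclohexa-3,5-diene-1,3-dicarboxylate (enantiomer of 11) | CCCCCCCCCCCCCCCCC1=CC(OS(=O)(=O)C(F)(F)F)=C(C(=O)OC(C)(C)C)[C@H](CO[Si](C)(C)C(C)(C)C)[C@H]1C(=O)OC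
F5 | step 5 | 2-tert-butyl 1,4-dimethyl (3S,4S)-3-[(tert-butyldimethylsilyloxy)methyl]-5-hexadecylcyclohexa-1,5-diene-1,2,4-tricarboxylate | CCCCCCCCCCCCCCCCC1=CC(C(=O)OC)=C(C(=O)OC(C)(C)C)[C@@H](CO[Si](C)(C)C(C)(C)C)[C@@H]1C(=O)OC
F6 | step 7 | 2-tert-butyl 1,4-dimethyl (1R,2R,3R,4S)-3-(bromomethyl)-5-hexadecylcyclohex-5-ene-1,2,4-tricarboxylate | CCCCCCCCCCCCCCCCC1=C[C@@H](C(=O)OC)[C@@H](C(=O)OC(C)(C)C)[C@@H](CBr)[C@@H]1C(=O)OC
F7 | step 7 | alkylzinc bromide of F6 (bromozinciomethyl in place of bromomethyl, same configuration) | CCCCCCCCCCCCCCCCC1=C[C@@H](C(=O)OC)[C@@H](C(=O)OC(C)(C)C)[C@@H](C[Zn]Br)[C@@H]1C(=O)OC
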